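## The problem

The target 25 is an 18-membered macrocyclic bis(bibenzyl). Four benzene rings are held in the large ring by two CH2CH2 bridges (ring A to ring D, ring B to ring C) and two diaryl ether oxygens (A–O–B and C–O–D). There is no stereocenter, so the task is regiochemistry on the arenes, the order of bond formation and the closure of the large ring against oligomerization. Ring A is the crowded piece: OH, the bridge carbon, the aryloxy oxygen and OMe sit on four adjacent carbons. Ring A is also a hydroquinone monomethyl ether, so its free phenol cannot be exposed to any oxidant. One methyl ether must survive beside two free phenols, which rules out a demethylating end-game and calls for protecting groups that come off without Lewis acids. The A–O–B ether is flanked on ring A by OMe and by the bridge and is the most hindered bond of the molecule. The feature that opens the key step is ring C: a 4-alkylphenol whose ortho carbon carries the oxygen that sits para to the bridge on ring D. The C–O–D ether is therefore the head-to-ortho ether of two 4-hydroxyphenethyl units, the bond that phenol oxidation forms.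

## Retrosynthesis

**End-game (25 from 24 from 23).** No skeletal bond is cut here. The ring A phenol is masked as its N,N-diethylcarbamate 24, and one bromine on ring C and two chlorines on ring D are added back to give macrocycle 23. The halogens are control elements for the ring closure and all leave in one hydrogenolysis. The carbamate is chosen over a simple ester because it alone survives ylides, borohydride and acid, directs the metalation that builds ring A, and keeps ring A non-phenolic during the oxidation. The forward steps must remove three aryl halogens without touching the diaryl ethers and then hydrolyse a hindered aryl carbamate.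

**Ring C carbon–oxygen bond (23 from 21).** The macrocycle is opened at the bond between the ortho carbon of ring C and the oxygen of ring D. Cutting the A–O–B ether instead would ask a macrocyclization to make the most hindered bond. Cutting a CH2CH2 bridge would need both ethers in place first and a ring-closing olefination through a strained stilbene. The chosen cut gives seco compound 21, whose two ends are both 4-alkylphenols and differ only in their halogens (dibromo on ring C, dichloro on ring D). The forward reaction must oxidize only ring C, let only the ring D oxygen attack, and close an 18-membered ring at high dilution.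

**Bridge B–C (21 from 20 from 17 and 18).** The benzylic carbon–carbon bond of the B–C bridge is cut as an alkene. Diimide saturates bis-stilbene 20 without touching aryl bromides or chlorides. Alkene 20 comes from the ylide of phosphonium salt 17 and purchased 3,5-dibromo-4-hydroxybenzaldehyde 18. Bringing the halogens in with the aldehyde avoids a late bromination, which would have to distinguish ring C from the electron-rich ring A. The Wittig reaction has to tolerate the aldehyde as its phenoxide.

**Bridge A–D (17 from 16, 15, 14, and 14 from 11 and 12).** Salt 17 is traced through benzylic alcohol 16 and aldehyde 15 to acetal 14. The A–D alkene of 14 is cut in the same way into phosphonium salt 11 and purchased 3,5-dichloro-4-hydroxybenzaldehyde 12. The acetal keeps the ring B carbon silent while the ring A arm is built, so the two different aldehydes are introduced one after the other without ambiguity. The ring A arm must come first because aryl bromides would not survive the metalation below.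

**Ring A bridge carbon (11 from 9, 8, and 8 from 6).** Salt 11 comes from alcohol 9 and aldehyde 8. The formyl carbon of 8 is cut from ring A at C-2, the carbon between the carbamate oxygen and the aryloxy oxygen of 6. This is the only position on ring A acidified by two flanking oxygens, so directed ortho-metalation places the carbon where electrophilic substitution would not. The forward step needs lithiation at C-2 and formylation before the carbamoyl group migrates.

**Ring A oxygen pattern and the A–O–B ether (6 from 5, 3, and 3 from 1 and 2).** Carbamate 6 is made from phenol 5, which comes from aldehyde 3 by exchange of CHO for OH (Baeyer–Villiger). Aldehyde 3 is cut at the diaryl ether into isovanillin 1 and the bromo acetal 2. The hindered ether is thus made first, intermolecularly, from two simple benzenes, and the formyl group of isovanillin serves as the latent para oxygen of ring A.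

## Roads not taken

**Alternative 1: ring B built by Diels–Alder reaction on a preformed macrocycle.**
- Cut: ring B is taken apart into a four-carbon 2-aryloxy-1,3-diene embedded in the macrocycle (A2) and the two carbons of ethynyl p-tolyl sulfone A4. A2 would come from the macrocyclic unsaturated aryl ester A3 by carbonyl methylenation with a titanium methylidene reagent.
- Forward key step: cycloaddition of A2 with A4 gives the racemic cyclohexa-1,4-dienyl sulfone A1. Double-bond migration and loss of the sulfonyl group as sulfinate would aromatize ring B.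
- Merits: the large ring is closed as an ester, a dependable macrocyclization on a flexible chain. The meta pattern of ring B follows from the polarity of diene and dienophile. No halogen ballast and no thallium are needed.
- Weak points: A2 is an aryl enol ether and hydrolyses easily. Methylenation of a conjugated aryl ester competes with loss of the phenoxide. The diene must reach an s-cis shape inside the ring. A1 can aromatize by expelling the ring A phenoxide instead of the sulfinate, which would open the macrocycle. Both diaryl-type oxygens, the ester, the diene and two benzyl ethers all have to be made first, so the count is higher.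
- Comparison: its ring closure is probably more reliable than the oxidative closure of 21 to 23. The chosen plan sets against this that all four rings are bought as benzenes and that its key reaction is known on this substrate class.

**Alternative 2: ring A ether made by addition–elimination on a bromoquinone monoketal.**
- Cut: the hindered A–O–B bond.
- Forward key step: in seco compound A6 the ring B phenoxide adds to the bromine-bearing β-carbon of the 3-bromo-4,4-dimethoxycyclohexadienone and bromide leaves, giving macrocyclic quinone monoketal A5. Reduction would turn the monoketal into the para-methoxyphenol of ring A, and hydrogenolysis of the benzyl ether could occur in the same operation.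
- Merits: the OH/OMe para pattern of ring A comes straight from the ketal. The most hindered ether is formed with an activated electrophile and no metal. The end-game is shorter than that of the chosen plan and no dehalogenation is needed.
- Weak points: the β-carbon attacked is fully substituted and lies between the ketal carbon and the bridge-bearing carbon, while the other enone β-carbon of A6 is an unhindered CH and invites the wrong conjugate addition. Quinone monoketals are sensitive to acid and to hard nucleophiles. Making A6 requires oxidative dearomatization of a bromophenol while the ring B phenol is masked, then unmasking beside the ketal. The hardest bond is left for the macrocyclization, with no direct model.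
- Comparison: if the closure worked, this road would be shorter after the key step and cleaner in waste. The chosen plan makes the hindered ether early and intermolecularly, and closes the ring at the unhindered ring C position.

**Alternative 3: ring D built from a 2-pyrone and an ynol ether.**
- Cut: ring D is divided into the four carbons C3–C6 of a 5-acyl-2-pyrone and the two carbons of an aryl ethynyl ether on the ring C oxygen, both in seco compound A7.
- Forward key step: intramolecular [4+2] addition across C3 and C6 of the pyrone, followed by cycloreversion that expels the lactone bridge, forms ring D and the macrocycle at once and gives ketone A8. One hydrogenolysis could then reduce the benzylic ketone to CH2 and cleave both benzyl ethers.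
- Merits: convergent. The ring closure is made irreversible by the extrusion. The polarity of ynol ether and acylpyrone matches the para pattern of ring D. The end-game is a single step.
- Weak points: aryl ethynyl ethers are fragile and would have to be made on an advanced phenol. The acylpyrone is attacked by bases and nucleophiles, and its CH2 next to the ketone is enolizable. The transition state must span the whole 18-membered ring across the para positions of the forming arene, and such cycloadditions usually need heat, which favours oligomers and decomposition of the ynol ether.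
- Comparison: in step economy after the key step this road is better. The chosen plan has a key reaction with close precedent for macrocyclic diaryl ethers and stable intermediates throughout.

Key step: step 13

## Route

Remark on the chemistry: the bromo acetal 2 (ethylene acetal of 3-bromobenzaldehyde) is taken as a purchased compound. Alkenes 14–17 and 20 are carried as E/Z mixtures because step 12 saturates both double bonds, so their SMILES carry no geometry.

Step 1
Reactants: 1 isovanillin (3-hydroxy-4-methoxybenzaldehyde); 2 2-(3-bromophenyl)-1,3-dioxolane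
Product: 3 3-[3-(1,3-dioxolan-2-yl)phenoxy]-4-methoxybenzaldehyde
Conditions: CuI (10 mol %), N,N-dimethylglycine hydrochloride (30 mol %), Cs2CO3, 1,4-dioxane, 100 °C
Reagents that add atoms: none
Why: Ligand-accelerated Ullmann diaryl ether synthesis between an unhindered meta-substituted aryl bromide and the phenoxide of 1; aldehyde and acetal tolerate the carbonate base.

Step 2
Reactants: 3 3-[3-(1,3-dioxolan-2-yl)phenoxy]-4-methoxybenzaldehyde
Product: 5 3-[3-(1,3-dioxolan-2-yl)phenoxy]-4-methoxyphenol, via aryl formate 4 (not isolated)
Conditions: mCPBA, NaHCO3, CH2Cl2, 0 °C to rt; then K2CO3 (cat.), MeOH, rt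
Reagents that add atoms: meta-chloroperoxybenzoic acid, OOC(=O)c1cccc(Cl)c1
Why: Baeyer–Villiger (Dakin-type) oxidation; the para-methoxy group makes the aryl group migrate, and the formate is cleaved by methanolysis while the buffer protects the acetal.

Step 3
Reactants: 5 3-[3-(1,3-dioxolan-2-yl)phenoxy]-4-methoxyphenol
Product: 6 3-[3-(1,3-dioxolan-2-yl)phenoxy]-4-methoxyphenyl N,N-diethylcarbamate
Conditions: Et2NCOCl, K2CO3, MeCN, reflux
Reagents that add atoms: N,N-diethylcarbamoyl chloride, CCN(CC)C(Cl)=O
Why: Standard O-carbamoylation of a phenoxide; the carbamate serves later as metalation director, base-stable protecting group and oxidation shield.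

Step 4
Reactants: 6 3-[3-(1,3-dioxolan-2-yl)phenoxy]-4-methoxyphenyl N,N-diethylcarbamate
Product: 8 3-[3-(1,3-dioxolan-2-yl)phenoxy]-2-formyl-4-methoxyphenyl N,N-diethylcarbamate, via aryllithium 7 (not isolated)
Conditions: s-BuLi, TMEDA, THF, −78 °C; DMF, −78 to 0 °C; aq. NH4Cl
Reagents that add atoms: N,N-dimethylformamide, CN(C)C=O
Why: Directed ortho-metalation of an aryl O-carbamate; C-2 lies between the carbamate and aryloxy oxygens and is the most acidic site, and formylation at −78 °C precedes the anionic ortho-Fries shift.

Step 5
Reactants: 8 3-[3-(1,3-dioxolan-2-yl)phenoxy]-2-formyl-4-methoxyphenyl N,N-diethylcarbamate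
Product: 9 3-[3-(1,3-dioxolan-2-yl)phenoxy]-2-(hydroxymethyl)-4-methoxyphenyl N,N-diethylcarbamate
Conditions: NaBH4, MeOH/THF, 0 °C
Reagents that add atoms: none
Why: Borohydride reduction of an aryl aldehyde; the low temperature and the poor acyl-donor character of the diethylcarbamate should prevent carbamoyl transfer to the new alcohol.

Step 6
Reactants: 9 3-[3-(1,3-dioxolan-2-yl)phenoxy]-2-(hydroxymethyl)-4-methoxyphenyl N,N-diethylcarbamate
Product: 11 {2-[(diethylcarbamoyl)oxy]-6-[3-(1,3-dioxolan-2-yl)phenoxy]-5-methoxybenzyl}triphenylphosphonium bromide, via benzylic bromide 10 (not isolated)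
Conditions: CBr4, PPh3, CH2Cl2, 0 °C; then PPh3, toluene, 80 °C
Reagents that add atoms: carbon tetrabromide, BrC(Br)(Br)Br; triphenylphosphine, c1ccc(cc1)P(c1ccccc1)c1ccccc1
Why: Appel bromination under neutral conditions keeps the acetal, and the reactive benzylic bromide is quaternized at once by triphenylphosphine (SN2).

Step 7
Reactants: 11 {2-[(diethylcarbamoyl)oxy]-6-[3-(1,3-dioxolan-2-yl)phenoxy]-5-methoxybenzyl}triphenylphosphonium bromide; 12 3,5-dichloro-4-hydroxybenzaldehyde
Product: 14 2-[2-(3,5-dichloro-4-hydroxyphenyl)ethenyl]-3-[3-(1,3-dioxolan-2-yl)phenoxy]-4-methoxyphenyl N,N-diethylcarbamate (E/Z mixture), via phosphorus ylide 13 (not isolated)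
Conditions: KOtBu (2.2 equiv), THF/DMF, 0 °C to rt; then AcOH
Reagents that add atoms: none
Why: Wittig olefination of a semistabilized benzylic ylide with a hydroxybenzaldehyde used as its potassium phenoxide; the two chlorines keep the phenoxide a weak donor so the aldehyde stays electrophilic, and alkene geometry is irrelevant.

Step 8
Reactants: 14 2-[2-(3,5-dichloro-4-hydroxyphenyl)ethenyl]-3-[3-(1,3-dioxolan-2-yl)phenoxy]-4-methoxyphenyl N,N-diethylcarbamate
Product: 15 2-[2-(3,5-dichloro-4-hydroxyphenyl)ethenyl]-3-(3-formylphenoxy)-4-methoxyphenyl N,N-diethylcarbamate (E/Z mixture)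
Conditions: 1 M aq. HCl, THF, rt
Reagents that add atoms: water, O
Why: Acid-catalysed hydrolysis of an aryl dioxolane; the carbamate, diaryl ether and stilbene are stable to dilute acid at room temperature.

Step 9
Reactants: 15 2-[2-(3,5-dichloro-4-hydroxyphenyl)ethenyl]-3-(3-formylphenoxy)-4-methoxyphenyl N,N-diethylcarbamate
Product: 16 2-[2-(3,5-dichloro-4-hydroxyphenyl)ethenyl]-3-[3-(hydroxymethyl)phenoxy]-4-methoxyphenyl N,N-diethylcarbamate (E/Z mixture)
Conditions: NaBH4, MeOH/THF, 0 °C
Reagents that add atoms: none
Why: Chemoselective borohydride reduction of the aldehyde; carbamate, alkene and aryl chlorides are inert.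

Step 10
Reactants: 16 2-[2-(3,5-dichloro-4-hydroxyphenyl)ethenyl]-3-[3-(hydroxymethyl)phenoxy]-4-methoxyphenyl N,N-diethylcarbamate
Product: 17 (3-{2-[2-(3,5-dichloro-4-hydroxyphenyl)ethenyl]-3-[(diethylcarbamoyl)oxy]-6-methoxyphenoxy}benzyl)triphenylphosphonium bromide (E/Z mixture)
Conditions: PPh3·HBr, MeCN, reflux
Reagents that add atoms: triphenylphosphine hydrobromide, [Br-].c1ccc(cc1)[PH+](c1ccccc1)c1ccccc1
Why: Direct conversion of a benzylic alcohol into its phosphonium salt with triphenylphosphine hydrobromide, the usual entry to Wittig salts in bis(bibenzyl) work; it tolerates the free phenol and needs no activating reagent that the phenol would consume.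

Step 11
Reactants: 17 (3-{2-[2-(3,5-dichloro-4-hydroxyphenyl)ethenyl]-3-[(diethylcarbamoyl)oxy]-6-methoxyphenoxy}benzyl)triphenylphosphonium bromide; 18 3,5-dibromo-4-hydroxybenzaldehyde
Product: 20 3-{3-[2-(3,5-dibromo-4-hydroxyphenyl)ethenyl]phenoxy}-2-[2-(3,5-dichloro-4-hydroxyphenyl)ethenyl]-4-methoxyphenyl N,N-diethylcarbamate (mixture of alkene isomers), via potassium phenoxide ylide 19 (not isolated)
Conditions: KOtBu (3.3 equiv), THF/DMF, 0 to 40 °C; then AcOH
Reagents that add atoms: none
Why: Second Wittig olefination, with one equivalent of base each for the ring D phenol, the benzylic position and the phenol of 18; the unhindered meta-benzyl ylide is more reactive than that of step 7.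

Step 12
Reactants: 20 3-{3-[2-(3,5-dibromo-4-hydroxyphenyl)ethenyl]phenoxy}-2-[2-(3,5-dichloro-4-hydroxyphenyl)ethenyl]-4-methoxyphenyl N,N-diethylcarbamate
Product: 21 3-{3-[2-(3,5-dibromo-4-hydroxyphenyl)ethyl]phenoxy}-2-[2-(3,5-dichloro-4-hydroxyphenyl)ethyl]-4-methoxyphenyl N,N-diethylcarbamate
Conditions: TsNHNH2, NaOAc, DME/H2O, reflux
Reagents that add atoms: none
Why: Diimide reduction: concerted syn transfer of two hydrogens saturates both stilbene double bonds of either geometry and leaves C–Br and C–Cl bonds untouched, which catalytic hydrogenation would not.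

Step 13
Reactants: 21 3-{3-[2-(3,5-dibromo-4-hydroxyphenyl)ethyl]phenoxy}-2-[2-(3,5-dichloro-4-hydroxyphenyl)ethyl]-4-methoxyphenyl N,N-diethylcarbamate
Product: 23 bromo dichloro macrocycle (18-membered ring; ring C bears OH flanked by Br and the new aryloxy oxygen, ring D bears Cl at both carbons ortho to that oxygen, ring A bears OMe and the diethylcarbamate), via bromodienone 22 (not isolated)
Conditions: Tl(NO3)3·3H2O (3 equiv), MeOH/THF, 1 mM, −20 to 0 °C; then Zn dust, AcOH, rt
Reagents that add atoms: none
Why: The reaction type is the known Tl(NO3)3 oxidative coupling of ortho,ortho'-dihalophenols to macrocyclic diaryl ethers with zinc work-up. The ring C phenoxide binds trivalent thallium and loses two electrons (thallium leaves as the monovalent ion), giving a phenoxonium-type 2,6-dibromo-4-alkylcyclohexadienone cation. The hydroxyl of the ring D dichlorophenol adds to a bromine-bearing ortho carbon, which closes the 18-membered ring by end-to-end carbon–oxygen bond formation and gives the racemic ortho-quinol ether dienone 22; zinc in acetic acid then reduces the C–Br bond at that sp3 carbon and the dienolate tautomerizes to the phenol, so no stereocenter remains. Chemoselectivity between the phenols comes from the halogens: the dibromophenol has the lower oxidation potential and is oxidized, while the dichlorophenol resists oxidation and acts as the oxygen nucleophile. The two ortho carbons of ring C are equivalent, the para carbon is blocked by the bridge, and any methanol adduct at the para carbon is returned to the phenol by the zinc step. Halogens on all four ortho positions exclude carbon–carbon coupling, the carbamate keeps ring A from reacting as a para-methoxyphenol, and millimolar dilution favours ring closure over dimers.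

Step 14
Reactants: 23 bromo dichloro macrocycle
Product: 24 halogen-free macrocycle, the ring A N,N-diethylcarbamate of the target
Conditions: H2 (1 atm), 10% Pd/C, NaOAc, MeOH, rt
Reagents that add atoms: none
Why: Catalytic hydrodehalogenation removes the aryl bromide and both aryl chlorides in the presence of base; bibenzyl CH2 groups, diaryl ethers and the carbamate are not hydrogenolysed.

Step 15
Reactants: 24 halogen-free macrocycle, the ring A N,N-diethylcarbamate of the target
Product: 25 target macrocycle CNP0179896.0
Conditions: KOH, EtOH/H2O, reflux, argon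
Reagents that add atoms: none
Why: Basic hydrolysis of an aryl N,N-diethylcarbamate (acyl–oxygen cleavage), run under argon and neutralized on work-up; the product has only phenol, ether and alkyl functions, which tolerate hot alkali.

## Compound list

1 | isovanillin (3-hydroxy-4-methoxybenzaldehyde) | COc1ccc(C=O)cc1O | starting material
2 | 2-(3-bromophenyl)-1,3-dioxolane | Brc1cccc(c1)C1OCCO1 | starting material
3 | 3-[3-(1,3-dioxolan-2-yl)phenoxy]-4-methoxybenzaldehyde | COc1ccc(C=O)cc1Oc1cccc(c1)C1OCCO1 | intermediate
4 | 3-[3-(1,3-dioxolan-2-yl)phenoxy]-4-methoxyphenyl formate (not isolated) | COc1ccc(OC=O)cc1Oc1cccc(c1)C1OCCO1 | intermediate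
5 | 3-[3-(1,3-dioxolan-2-yl)phenoxy]-4-methoxyphenol | COc1ccc(O)cc1Oc1cccc(c1)C1OCCO1 | intermediate
6 | 3-[3-(1,3-dioxolan-2-yl)phenoxy]-4-methoxyphenyl N,N-diethylcarbamate | CCN(CC)C(=O)Oc1ccc(OC)c(c1)Oc1cccc(c1)C1OCCO1 | intermediate
7 | 2-lithio derivative of 6, lithium between the carbamate and aryloxy oxygens (not isolated) | CCN(CC)C(=O)Oc1ccc(OC)c(Oc2cccc(c2)C2OCCO2)c1[Li] | intermediate
8 | 3-[3-(1,3-dioxolan-2-yl)phenoxy]-2-formyl-4-methoxyphenyl N,N-diethylcarbamate | CCN(CC)C(=O)Oc1ccc(OC)c(Oc2cccc(c2)C2OCCO2)c1C=O | intermediate
9 | 3-[3-(1,3-dioxolan-2-yl)phenoxy]-2-(hydroxymethyl)-4-methoxyphenyl N,N-diethylcarbamate | CCN(CC)C(=O)Oc1ccc(OC)c(Oc2cccc(c2)C2OCCO2)c1CO | intermediate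
10 | 2-(bromomethyl)-3-[3-(1,3-dioxolan-2-yl)phenoxy]-4-methoxyphenyl N,N-diethylcarbamate (not isolated) | CCN(CC)C(=O)Oc1ccc(OC)c(Oc2cccc(c2)C2OCCO2)c1CBr | intermediate
11 | {2-[(diethylcarbamoyl)oxy]-6-[3-(1,3-dioxolan-2-yl)phenoxy]-5-methoxybenzyl}triphenylphosphonium bromide | CCN(CC)C(=O)Oc1ccc(OC)c(Oc2cccc(c2)C2OCCO2)c1C[P+](c1ccccc1)(c1ccccc1)c1ccccc1.[Br-] | intermediate
12 | 3,5-dichloro-4-hydroxybenzaldehyde | O=Cc1cc(Cl)c(O)c(Cl)c1 | starting material
13 | triphenylphosphonium ylide of 11 (not isolated) | CCN(CC)C(=O)Oc1ccc(OC)c(Oc2cccc(c2)C2OCCO2)c1C=P(c1ccccc1)(c1ccccc1)c1ccccc1 | intermediate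
14 | 2-[2-(3,5-dichloro-4-hydroxyphenyl)ethenyl]-3-[3-(1,3-dioxolan-2-yl)phenoxy]-4-methoxyphenyl N,N-diethylcarbamate (E/Z mixture) | CCN(CC)C(=O)Oc1ccc(OC)c(Oc2cccc(c2)C2OCCO2)c1C=Cc1cc(Cl)c(O)c(Cl)c1 | intermediate
15 | 2-[2-(3,5-dichloro-4-hydroxyphenyl)ethenyl]-3-(3-formylphenoxy)-4-methoxyphenyl N,N-diethylcarbamate (E/Z mixture) | CCN(CC)C(=O)Oc1ccc(OC)c(Oc2cccc(C=O)c2)c1C=Cc1cc(Cl)c(O)c(Cl)c1 | intermediate
16 | 2-[2-(3,5-dichloro-4-hydroxyphenyl)ethenyl]-3-[3-(hydroxymethyl)phenoxy]-4-methoxyphenyl N,N-diethylcarbamate (E/Z mixture) | CCN(CC)C(=O)Oc1ccc(OC)c(Oc2cccc(CO)c2)c1C=Cc1cc(Cl)c(O)c(Cl)c1 | intermediate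
17 | (3-{2-[2-(3,5-dichloro-4-hydroxyphenyl)ethenyl]-3-[(diethylcarbamoyl)oxy]-6-methoxyphenoxy}benzyl)triphenylphosphonium bromide (E/Z mixture) | CCN(CC)C(=O)Oc1ccc(OC)c(Oc2cccc(C[P+](c3ccccc3)(c3ccccc3)c3ccccc3)c2)c1C=Cc1cc(Cl)c(O)c(Cl)c1.[Br-] | intermediate
18 | 3,5-dibromo-4-hydroxybenzaldehyde | O=Cc1cc(Br)c(O)c(Br)c1 | starting material
19 | ylide of 17 as its potassium phenoxide (not isolated) | CCN(CC)C(=O)Oc1ccc(OC)c(Oc2cccc(C=P(c3ccccc3)(c3ccccc3)c3ccccc3)c2)c1C=Cc1cc(Cl)c([O-])c(Cl)c1.[K+] | intermediate
20 | 3-{3-[2-(3,5-dibromo-4-hydroxyphenyl)ethenyl]phenoxy}-2-[2-(3,5-dichloro-4-hydroxyphenyl)ethenyl]-4-methoxyphenyl N,N-diethylcarbamate (mixture of alkene isomers) | CCN(CC)C(=O)Oc1ccc(OC)c(Oc2cccc(C=Cc3cc(Br)c(O)c(Br)c3)c2)c1C=Cc1cc(Cl)c(O)c(Cl)c1 | intermediate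
21 | 3-{3-[2-(3,5-dibromo-4-hydroxyphenyl)ethyl]phenoxy}-2-[2-(3,5-dichloro-4-hydroxyphenyl)ethyl]-4-methoxyphenyl N,N-diethylcarbamate (seco precursor) | COc1ccc(OC(=O)N(CC)CC)c(CCc2cc(Cl)c(O)c(Cl)c2)c1Oc1cccc(CCc2cc(Br)c(O)c(Br)c2)c1 | intermediate
22 | macrocyclic 6-aryloxy-2,6-dibromocyclohexa-2,4-dienone (ring C dearomatized, sp3 carbon bearing Br and the ring D oxygen, racemic; not isolated) | COc1ccc(OC(=O)N(CC)CC)c2c1Oc1cccc(c1)CCC1=CC(Br)(Oc3c(Cl)cc(cc3Cl)CC2)C(=O)C(Br)=C1 | intermediate
23 | bromo dichloro macrocycle (ring A diethylcarbamate; ring C 2-aryloxy-6-bromophenol; ring D 2,6-dichloroaryl ether) | COc1ccc(OC(=O)N(CC)CC)c2c1Oc1cccc(c1)CCc1cc(Br)c(O)c(c1)Oc1c(Cl)cc(cc1Cl)CC2 | intermediate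
24 | halogen-free macrocycle, ring A N,N-diethylcarbamate of the target | COc1ccc(OC(=O)N(CC)CC)c2c1Oc1cccc(c1)CCc1ccc(O)c(c1)Oc1ccc(cc1)CC2 | intermediate
25 | CNP0179896.0 (macrocyclic bis(bibenzyl) diether with ring A OMe/OH and ring C OH) | COc1ccc(O)c2c1Oc1cccc(c1)CCc1ccc(O)c(c1)Oc1ccc(cc1)CC2 | target

## Step count and risks

Total step count: 15. Longest linear sequence: 15 steps (1 to 25).

**Step 13 (key step).** The most likely failure is that the oxidation is not confined to ring C, or that intermolecular coupling and methanol capture of the oxidized ring outrun the 18-membered ring closure. Fallback: widen the gap between the two phenols by making ring C a diiodophenol, which is oxidized under milder and more dilute conditions. The fallback sets out from salt 17 and returns at macrocycle 24. Ylide 19 is condensed with 4-hydroxy-3,5-diiodobenzaldehyde F1 to give the diiodo bis-stilbene F2, and diimide reduction gives the diiodo dichloro seco compound F3. Oxidation with Tl(NO3)3 and zinc reduction proceed through the iododienone F4 to the iodo dichloro macrocycle F5. Hydrogenolysis over Pd/C with NaOAc then gives 24.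

**Step 4.** Deprotonation may occur at the open ortho position C-6 of ring A, or at the acetal carbon, or the carbamoyl group may shift before formylation. Fallback with a silicon blocking group, from 6 back to 8: if metalation takes C-6, the 6-lithio species F6 is quenched with Me3SiCl to give the 6-trimethylsilyl carbamate F7. A second metalation can then only give the 2-lithio-6-silyl species F8, which is formylated with DMF to the 2-formyl-6-trimethylsilyl carbamate F9. Ipso-protodesilylation with CsF in wet DMF delivers 8.

**Step 7.** The hindered ylide 13 may react too slowly with the phenoxide form of 12, leaving time for carbamoyl transfer to the ylide carbon. Fallback, from 12 and ylide 13 back to aldehyde 15: 12 is converted with MeOCH2Cl and iPr2NEt into 3,5-dichloro-4-(methoxymethoxy)benzaldehyde F10, a neutral and more electrophilic aldehyde. Olefination with 13 at low temperature gives the methoxymethyl-protected stilbene acetal F11. Treatment with HCl in MeOH/THF at 50 °C removes the methoxymethyl group and the dioxolane together and gives 15, so step 8 is absorbed.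

**Step 11.** The trianionic mixture (two phenoxides and the ylide) may be poorly soluble and the olefination incomplete. Fallback, from 18 and ylide 19 back to 20: 18 is protected as 3,5-dibromo-4-(methoxymethoxy)benzaldehyde F12. Wittig reaction with 19 gives the mono-protected bis-stilbene F13, and HCl in MeOH removes the methoxymethyl group to give 20.

**Step 14.** Hydrogenolysis of the two chlorines that flank the diaryl ether oxygen may stall after the bromine has gone. Fallback, from 23 directly to 25 with no new compound: Raney Ni–Al alloy in aqueous KOH/MeOH at 60–80 °C is a dissolving-alloy hydrodehalogenation of halophenols, and the alkali cleaves the carbamate in the same operation.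

## Further compounds

F1 | step 13 | 4-hydroxy-3,5-diiodobenzaldehyde | O=Cc1cc(I)c(O)c(I)c1
F2 | step 13 | 3-{3-[2-(4-hydroxy-3,5-diiodophenyl)ethenyl]phenoxy}-2-[2-(3,5-dichloro-4-hydroxyphenyl)ethenyl]-4-methoxyphenyl N,N-diethylcarbamate (mixture of alkene isomers) | CCN(CC)C(=O)Oc1ccc(OC)c(Oc2cccc(C=Cc3cc(I)c(O)c(I)c3)c2)c1C=Cc1cc(Cl)c(O)c(Cl)c1
F3 | step 13 | 3-{3-[2-(4-hydroxy-3,5-diiodophenyl)ethyl]phenoxy}-2-[2-(3,5-dichloro-4-hydroxyphenyl)ethyl]-4-methoxyphenyl N,N-diethylcarbamate | COc1ccc(OC(=O)N(CC)CC)c(CCc2cc(Cl)c(O)c(Cl)c2)c1Oc1cccc(CCc2cc(I)c(O)c(I)c2)c1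
F4 | step 13 | macrocyclic 6-aryloxy-2,6-diiodocyclohexa-2,4-dienone (racemic, not isolated) | COc1ccc(OC(=O)N(CC)CC)c2c1Oc1cccc(c1)CCC1=CC(I)(Oc3c(Cl)cc(cc3Cl)CC2)C(=O)C(I)=C1
F5 | step 13 | iodo dichloro macrocycle (ring C 2-aryloxy-6-iodophenol) | COc1ccc(OC(=O)N(CC)CC)c2c1Oc1cccc(c1)CCc1cc(I)c(O)c(c1)Oc1c(Cl)cc(cc1Cl)CC2
F6 | step 4 | 6-lithio derivative of 6 (lithium at the open ortho position, not isolated) | CCN(CC)C(=O)Oc1c([Li])cc(OC)c(Oc2cccc(c2)C2OCCO2)c1
F7 | step 4 | 5-[3-(1,3-dioxolan-2-yl)phenoxy]-4-methoxy-2-(trimethylsilyl)phenyl N,N-diethylcarbamate | CCN(CC)C(=O)Oc1c([Si](C)(C)C)cc(OC)c(Oc2cccc(c2)C2OCCO2)c1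
F8 | step 4 | 2-lithio-6-trimethylsilyl derivative of 6 (not isolated) | CCN(CC)C(=O)Oc1c([Si](C)(C)C)cc(OC)c(Oc2cccc(c2)C2OCCO2)c1[Li]
F9 | step 4 | 3-[3-(1,3-dioxolan-2-yl)phenoxy]-2-formyl-4-methoxy-6-(trimethylsilyl)phenyl N,N-diethylcarbamate | CCN(CC)C(=O)Oc1c([Si](C)(C)C)cc(OC)c(Oc2cccc(c2)C2OCCO2)c1C=O
F10 | step 7 | 3,5-dichloro-4-(methoxymethoxy)benzaldehyde | COCOc1c(Cl)cc(C=O)cc1Cl
F11 | step 7 | 2-{2-[3,5-dichloro-4-(methoxymethoxy)phenyl]ethenyl}-3-[3-(1,3-dioxolan-2-yl)phenoxy]-4-methoxyphenyl N,N-diethylcarbamate (E/Z mixture) | CCN(CC)C(=O)Oc1ccc(OC)c(Oc2cccc(c2)C2OCCO2)c1C=Cc1cc(Cl)c(OCOC)c(Cl)c1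
F12 | step 11 | 3,5-dibromo-4-(methoxymethoxy)benzaldehyde | COCOc1c(Br)cc(C=O)cc1Br
F13 | step 11 | 3-(3-{2-[3,5-dibromo-4-(methoxymethoxy)phenyl]ethenyl}phenoxy)-2-[2-(3,5-dichloro-4-hydroxyphenyl)ethenyl]-4-methoxyphenyl N,N-diethylcarbamate (mixture of alkene isomers) | CCN(CC)C(=O)Oc1ccc(OC)c(Oc2cccc(C=Cc3cc(Br)c(OCOC)c(Br)c3)c2)c1C=Cc1cc(Cl)c(O)c(Cl)c1
F0 | step 14 | none | none
A1 | alternative 1 | macrocyclic 1-aryloxycyclohexa-1,4-dienyl p-tolyl sulfone (racemic) | COc1ccc(OCc3ccccc3)c2c1OC1=CC(C(=CC1)S(=O)(=O)c1ccc(C)cc1)CCc1ccc(OCc3ccccc3)c(c1)Oc1ccc(cc1)CC2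
A2 | alternative 1 | macrocyclic 2-aryloxy-1,3-diene, dibenzyl ether | COc1ccc(OCc3ccccc3)c2c1OC(=C)/C=C/CCc1ccc(OCc3ccccc3)c(c1)Oc1ccc(cc1)CC2
A3 | alternative 1 | macrocyclic (E)-unsaturated aryl ester (macrolactone), dibenzyl ether | COc1ccc(OCc3ccccc3)c2c1OC(=O)/C=C/CCc1ccc(OCc3ccccc3)c(c1)Oc1ccc(cc1)CC2
A4 | alternative 1 | ethynyl p-tolyl sulfone | Cc1ccc(cc1)S(=O)(=O)C#C
A5 | alternative 2 | macrocyclic aryloxy quinone monoketal, ring C benzyl ether | COC1(OC)C=CC(=O)C2=C1Oc1cccc(c1)CCc1ccc(OCc3ccccc3)c(c1)Oc1ccc(cc1)CC2
A6 | alternative 2 | seco 3-bromo-4,4-dimethoxycyclohexa-2,5-dienone with free ring B phenol | COC1(OC)C=CC(=O)C(CCc2ccc(Oc3cc(CCc4cccc(O)c4)ccc3OCc3ccccc3)cc2)=C1Br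
A7 | alternative 3 | seco 5-acyl-2-pyrone with aryl ethynyl ether on the ring C oxygen | C#COc1cc(CCc2cccc(Oc3c(OC)ccc(OCc4ccccc4)c3CC(=O)C3=COC(=O)C=C3)c2)ccc1OCc1ccccc1
A8 | alternative 3 | macrocyclic aryl ketone, dibenzyl ether | COc1ccc(OCc3ccccc3)c2c1Oc1cccc(c1)CCc1ccc(OCc3ccccc3)c(c1)Oc1ccc(cc1)C(=O)C2
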